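**Plan**
- Retrosynthesis: first cut the C3–O ester bond, which releases (Z)-2-(acetoxymethyl)but-2-enoic acid (made from but-2-ynoic acid). Then cut the benzene ring at C3a–C4 and C5–C6 into but-3-yn-2-one and a diene C6=C7–C7a=C3a whose C7a=C3a bond lies inside a 2,3-dihydrofuran. Finally cut C6–C7 (ester enolate plus lactone) back to a lactone from 2-deoxy-D-ribose.
- Enabling feature: the arene carries oxygen at C7a (O1) and C6 in a 1,3 relation, the acetyl group on C5 ortho to the C6 hydroxyl, and hydrogen at C4 and C7. This is the pattern that a 1,3-dioxygenated ketene-acetal diene and an ynone deliver. C3 and C2 of the dihydrofuran map onto C3 and C4 of the sugar.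
- Forward order: the oxygen ring is the furanose ring of the sugar, kept as the lactone. C5 of the sugar becomes the isopropenyl group, an acetate unit is added at C1, and the diene is formed. The benzene ring closes last by [4+2] cycloaddition and aromatisation, followed by desilylation and acylation.
- Stereochemistry: C2 (R) and C3 (S), trans, are C4 and C3 of 2-deoxy-D-ribose and are never broken. The Z-olefin of the side chain comes from a syn-hydroalumination.

Key step: step 11

Remark: from the diene onward, ring atoms carry the benzofuran numbering of the target (O1, C2, C3, C3a, C4 to C7, C7a). Centres that are formed and later destroyed (carbinol carbon of 6, anomeric carbon of 11 and 12, C3a and C6 of 17, C3a of 18) are carried as mixtures and left open in the SMILES.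

**Route**

Step 1
Reactants: 1 2-deoxy-D-ribose
Product: 2 2-deoxy-D-ribono-1,4-lactone
Conditions: Br2, H2O, 23 °C, dark
Reagents that add atoms: none
Why: Aqueous bromine oxidises the anomeric hemiacetal of the furanose form to the γ-lactone (aldose-to-aldonolactone oxidation) and leaves the C3 and C4 carbinol centres untouched.

Step 2
Reactants: 2 2-deoxy-D-ribono-1,4-lactone
Product: 3 (4S,5R)-4-(tert-butyldimethylsilyloxy)-5-[(tert-butyldimethylsilyloxy)methyl]oxolan-2-one
Conditions: TBSCl, imidazole, DMF, 23 °C
Reagents that add atoms: tert-butyldimethylsilyl chloride, CC(C)(C)[Si](C)(C)Cl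
Why: Standard silyl ether formation (silyl chloride, imidazole) caps both hydroxyls, since the secondary one cannot be silylated selectively in the presence of the primary one.

Step 3
Reactants: 3 (4S,5R)-4-(tert-butyldimethylsilyloxy)-5-[(tert-butyldimethylsilyloxy)methyl]oxolan-2-one
Product: 4 (4S,5R)-4-(tert-butyldimethylsilyloxy)-5-(hydroxymethyl)oxolan-2-one
Conditions: CF3CO2H/H2O/THF (1:1:4), 0 °C
Reagents that add atoms: none
Why: Acid-catalysed hydrolysis of silyl ethers depends strongly on steric hindrance, so the primary ether should be cleaved selectively and the secondary one at C3 should stay (selective desilylation).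

Step 4
Reactants: 4 (4S,5R)-4-(tert-butyldimethylsilyloxy)-5-(hydroxymethyl)oxolan-2-one
Product: 5 (2S,3S)-3-(tert-butyldimethylsilyloxy)-5-oxooxolane-2-carbaldehyde
Conditions: Dess–Martin periodinane, CH2Cl2, 0 → 23 °C; used crude
Reagents that add atoms: none
Why: Dess–Martin oxidation of the primary alcohol is non-basic, so the aldehyde should form without epimerisation at the α-oxygenated carbon or β-elimination of the silyloxy group.

Step 5
Reactants: 5 (2S,3S)-3-(tert-butyldimethylsilyloxy)-5-oxooxolane-2-carbaldehyde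
Product: 6 (4S,5R)-4-(tert-butyldimethylsilyloxy)-5-(1-hydroxyethyl)oxolan-2-one (both carbinol epimers)
Conditions: MeMgBr (1.1 equiv), THF, −78 °C; aq. NH4Cl
Reagents that add atoms: methylmagnesium bromide, C[Mg]Br
Why: Grignard addition at −78 °C discriminates the far more electrophilic α-alkoxy aldehyde from the lactone; the new carbinol centre is not controlled because it is oxidised away in step 6.

Step 6
Reactants: 6 (4S,5R)-4-(tert-butyldimethylsilyloxy)-5-(1-hydroxyethyl)oxolan-2-one
Product: 7 (4S,5S)-5-acetyl-4-(tert-butyldimethylsilyloxy)oxolan-2-one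
Conditions: Dess–Martin periodinane, CH2Cl2, 0 → 23 °C
Reagents that add atoms: none
Why: Dess–Martin oxidation of the secondary alcohol gives the methyl ketone under conditions that do not enolise the adjacent stereocentre.

Step 7
Reactants: 7 (4S,5S)-5-acetyl-4-(tert-butyldimethylsilyloxy)oxolan-2-one
Product: 8 (4S,5R)-4-(tert-butyldimethylsilyloxy)-5-(prop-1-en-2-yl)oxolan-2-one
Conditions: Zn, CH2Br2, TiCl4, THF/CH2Cl2, 0 → 23 °C
Reagents that add atoms: dibromomethane, BrCBr
Why: Lombardo methylenation uses a non-basic zinc–titanium methylene reagent that olefinates ketones but not lactones and does not enolise the substrate, so the configuration next to the ketone is kept.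

Step 8
Reactants: 8 (4S,5R)-4-(tert-butyldimethylsilyloxy)-5-(prop-1-en-2-yl)oxolan-2-one; 9 methyl acetate
Product: 11 methyl 2-[(4S,5R)-4-(tert-butyldimethylsilyloxy)-2-hydroxy-5-(prop-1-en-2-yl)oxolan-2-yl]acetate (both anomers), via lithium enolate of methyl acetate 10 (not isolated)
Conditions: LiN(iPr)2, 9, THF, −78 °C; then 8, −78 °C; AcOH quench at −78 °C
Reagents that add atoms: none
Why: Claisen-type addition of the ester enolate to the lactone carbonyl stops at the tetrahedral lithium alkoxide at −78 °C and gives the hemiketal on cold quench, as in additions of ester enolates to aldonolactones; the low temperature keeps enolisation of the lactone and β-elimination of the silyloxy group in check.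

Step 9
Reactants: 11 methyl 2-[(4S,5R)-4-(tert-butyldimethylsilyloxy)-2-hydroxy-5-(prop-1-en-2-yl)oxolan-2-yl]acetate
Product: 13 methyl (2E)-2-[(4S,5R)-4-(tert-butyldimethylsilyloxy)-5-(prop-1-en-2-yl)oxolan-2-ylidene]acetate, via hemiketal trifluoroacetate 12 (not isolated)
Conditions: (CF3CO)2O, pyridine, CH2Cl2, 0 → 23 °C
Reagents that add atoms: none
Why: Acylation of the hemiketal hydroxyl and E1cB-type elimination toward the acidic methylene next to the ester (dehydration of a β-keto ester hemiketal) gives the conjugated exocyclic enol ether, for which the E isomer is thermodynamically preferred.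

Step 10
Reactants: 13 methyl (2E)-2-[(4S,5R)-4-(tert-butyldimethylsilyloxy)-5-(prop-1-en-2-yl)oxolan-2-ylidene]acetate
Product: 15 tert-butyl-{[(2R,3S)-5-[2-methoxy-2-(trimethylsilyloxy)ethenyl]-2-(prop-1-en-2-yl)-2,3-dihydrofuran-3-yl]oxy}dimethylsilane (ketene acetal geometry immaterial), via lithium dienolate 14 (not isolated)
Conditions: LiN(iPr)2, THF, −78 °C; Me3SiCl, −78 → 0 °C; pentane, filtration under argon; used at once
Reagents that add atoms: chlorotrimethylsilane, C[Si](C)(C)Cl
Why: Kinetic γ-deprotonation of the β-alkoxy enoate at the ring methylene that lies cis to the ester carbonyl, followed by O-silylation of the extended enolate, is the standard preparation of 1-alkoxy-1-silyloxy-3-alkoxydienes from 3-alkoxy-enoates; at −78 °C the β-silyloxy group is too poor a leaving group to be expelled before silylation.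

Step 11
Reactants: 15 tert-butyl-{[(2R,3S)-5-[2-methoxy-2-(trimethylsilyloxy)ethenyl]-2-(prop-1-en-2-yl)-2,3-dihydrofuran-3-yl]oxy}dimethylsilane; 16 but-3-yn-2-one
Product: 19 1-[(2R,3S)-3-(tert-butyldimethylsilyloxy)-6-hydroxy-2-(prop-1-en-2-yl)-2,3-dihydro-1-benzofuran-5-yl]ethanone, via cyclohexa-1,4-diene cycloadduct 17 (not isolated), via cyclohexadienone 18 (not isolated)
Conditions: 16 (1.5 equiv), toluene, −20 → 23 °C, no acid or Lewis acid; then aq. citric acid, THF, 0 °C
Reagents that add atoms: none
Why: The electron-rich diene C6=C7–C7a=C3a (largest HOMO coefficient at C3a, raised by O1 and by the two ketene acetal oxygens) and the ynone (largest LUMO coefficient at its terminal carbon) should combine in a concerted but asynchronous normal-demand Diels–Alder reaction in which C3a–C4 forms ahead of C5–C6. The closest known reaction type is the cycloaddition of 1-alkoxy-1-silyloxy-3-alkoxybutadienes (Brassard-type) and 1-alkoxy-3-silyloxybutadienes (Danishefsky-type) with alkynyl ketones and propiolates, which gives ortho-acylphenols after elimination. The benzene ring is closed by this intermolecular [4+2] event as the cyclohexa-1,4-diene 17; mild acid hydrolyses its silyl ketal to dienone 18 with loss of trimethylsilanol and methanol, and 18 tautomerises to the phenol through its C3a–H. No lasting stereocentre is created, since C3a and C6 of 17 become sp2, and C2 and C3 are spectators inherited from the sugar. The step needs regioselectivity, which the matched polarisation of the two partners secures so that the acetyl group lands on C5 next to the C6 hydroxyl and hydrogen on C4. It also needs the allylic C3 silyloxy group to survive, which is secured by its poor leaving-group ability, the absence of protic or Lewis acid during the cycloaddition and the low temperature.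

Step 12
Reactants: 19 1-[(2R,3S)-3-(tert-butyldimethylsilyloxy)-6-hydroxy-2-(prop-1-en-2-yl)-2,3-dihydro-1-benzofuran-5-yl]ethanone
Product: 20 1-[(2R,3S)-3,6-dihydroxy-2-(prop-1-en-2-yl)-2,3-dihydro-1-benzofuran-5-yl]ethanone
Conditions: HF·pyridine, pyridine, THF, 0 → 23 °C
Reagents that add atoms: none
Why: Fluoride-driven cleavage of the secondary silyl ether with pyridine-buffered HF·pyridine (desilylation) is near neutral, so the electron-rich benzylic alcohol should neither ionise nor dehydrate to the benzofuran, and C3 keeps its configuration because only the O–Si bond breaks.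

Step 13
Reactants: 21 but-2-ynoic acid
Product: 22 tert-butyl but-2-ynoate
Conditions: isobutene, H2SO4 (cat.), CH2Cl2, sealed tube, 23 °C
Reagents that add atoms: 2-methylpropene, C=C(C)C
Why: Acid-catalysed addition of the carboxylic acid to isobutene (tert-butyl ester formation) masks the acid as an ester that resists 1,2-reduction and can later be removed without base.

Step 14
Reactants: 22 tert-butyl but-2-ynoate
Product: 24 tert-butyl (2Z)-2-(hydroxymethyl)but-2-enoate, via vinylalane 23 (not isolated)
Conditions: iBu2AlH, N-methylmorpholine N-oxide, THF, 0 °C; then CH2O (gas, from cracked paraformaldehyde), 0 → 23 °C; H2O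
Reagents that add atoms: formaldehyde, C=O
Why: The iBu2AlH–amine oxide complex adds H and Al syn across the ynoate with aluminium on the α-carbon (conjugate hydroalumination), and the α-alumino acrylate adds to formaldehyde with retention (vinylalumination, a reductive aldol reaction), so that the hydroxymethyl group ends cis to the β-hydrogen and the methyl group cis to the ester, i.e. Z.

Step 15
Reactants: 24 tert-butyl (2Z)-2-(hydroxymethyl)but-2-enoate
Product: 25 tert-butyl (2Z)-2-(acetoxymethyl)but-2-enoate
Conditions: Ac2O, pyridine, CH2Cl2, 0 → 23 °C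
Reagents that add atoms: acetic anhydride, CC(=O)OC(C)=O
Why: Acetylation of the primary allylic alcohol with acetic anhydride and pyridine is a plain O-acylation that does not touch the olefin geometry.

Step 16
Reactants: 25 tert-butyl (2Z)-2-(acetoxymethyl)but-2-enoate
Product: 26 (2Z)-2-(acetoxymethyl)but-2-enoic acid
Conditions: CF3CO2H, CH2Cl2, 0 → 23 °C
Reagents that add atoms: none
Why: Acidolysis of the tert-butyl ester (E1 loss of isobutene) frees the acid without base or nucleophile, so neither the acetate nor the Z-olefin is affected.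

Step 17
Reactants: 20 1-[(2R,3S)-3,6-dihydroxy-2-(prop-1-en-2-yl)-2,3-dihydro-1-benzofuran-5-yl]ethanone; 26 (2Z)-2-(acetoxymethyl)but-2-enoic acid
Product: 28 (2R,3S)-5-acetyl-6-hydroxy-2-(prop-1-en-2-yl)-2,3-dihydro-1-benzofuran-3-yl (2Z)-2-(acetoxymethyl)but-2-enoate, via acid chloride 27 (not isolated)
Conditions: 26, Me2C=C(Cl)NMe2, CH2Cl2, 0 °C; then 20, pyridine, CH2Cl2, −20 → 0 °C
Reagents that add atoms: none
Why: The α-chloroenamine turns the acid into its chloride under neutral conditions and the chloride acylates the secondary C3 alcohol in the presence of pyridine (nucleophilic acyl substitution), while the C6 phenol, held in a hydrogen bond to the C5 acetyl group, is much less nucleophilic; no nucleophilic catalyst is present, so the Z-olefin and the allylic acetate should persist, and C3 keeps its configuration because its C–O bond is not broken.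

**Compound list**

1 | 2-deoxy-D-ribose, (3S,4R)-3,4,5-trihydroxypentanal | O=CC[C@H](O)[C@H](O)CO | starting material
2 | 2-deoxy-D-ribono-1,4-lactone, (4S,5R)-4-hydroxy-5-(hydroxymethyl)oxolan-2-one | OC[C@H]1OC(=O)C[C@@H]1O | intermediate
3 | (4S,5R)-4-(tert-butyldimethylsilyloxy)-5-[(tert-butyldimethylsilyloxy)methyl]oxolan-2-one | CC(C)(C)[Si](C)(C)OC[C@H]1OC(=O)C[C@@H]1O[Si](C)(C)C(C)(C)C | intermediate
4 | (4S,5R)-4-(tert-butyldimethylsilyloxy)-5-(hydroxymethyl)oxolan-2-one | OC[C@H]1OC(=O)C[C@@H]1O[Si](C)(C)C(C)(C)C | intermediate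
5 | (2S,3S)-3-(tert-butyldimethylsilyloxy)-5-oxooxolane-2-carbaldehyde | O=C[C@H]1OC(=O)C[C@@H]1O[Si](C)(C)C(C)(C)C | intermediate
6 | (4S,5R)-4-(tert-butyldimethylsilyloxy)-5-(1-hydroxyethyl)oxolan-2-one, carbinol epimers | CC(O)[C@H]1OC(=O)C[C@@H]1O[Si](C)(C)C(C)(C)C | intermediate
7 | (4S,5S)-5-acetyl-4-(tert-butyldimethylsilyloxy)oxolan-2-one | CC(=O)[C@H]1OC(=O)C[C@@H]1O[Si](C)(C)C(C)(C)C | intermediate
8 | (4S,5R)-4-(tert-butyldimethylsilyloxy)-5-(prop-1-en-2-yl)oxolan-2-one | C=C(C)[C@H]1OC(=O)C[C@@H]1O[Si](C)(C)C(C)(C)C | intermediate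
9 | methyl acetate | COC(C)=O | starting material
10 | lithium enolate of methyl acetate (lithium 1-methoxyethenolate) | C=C(OC)O[Li] | intermediate
11 | methyl 2-[(4S,5R)-4-(tert-butyldimethylsilyloxy)-2-hydroxy-5-(prop-1-en-2-yl)oxolan-2-yl]acetate, anomers | C=C(C)[C@H]1OC(O)(CC(=O)OC)C[C@@H]1O[Si](C)(C)C(C)(C)C | intermediate
12 | trifluoroacetate of hemiketal 11 | C=C(C)[C@H]1OC(OC(=O)C(F)(F)F)(CC(=O)OC)C[C@@H]1O[Si](C)(C)C(C)(C)C | intermediate
13 | methyl (2E)-2-[(4S,5R)-4-(tert-butyldimethylsilyloxy)-5-(prop-1-en-2-yl)oxolan-2-ylidene]acetate | C=C(C)[C@H]1O/C(=C/C(=O)OC)C[C@@H]1O[Si](C)(C)C(C)(C)C | intermediate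
14 | lithium dienolate of 13 (ring C=C in place, lithium on the ester oxygen) | C=C(C)[C@H]1OC(C=C(OC)O[Li])=C[C@@H]1O[Si](C)(C)C(C)(C)C | intermediate
15 | tert-butyl-{[(2R,3S)-5-[2-methoxy-2-(trimethylsilyloxy)ethenyl]-2-(prop-1-en-2-yl)-2,3-dihydrofuran-3-yl]oxy}dimethylsilane | C=C(C)[C@H]1OC(C=C(OC)O[Si](C)(C)C)=C[C@@H]1O[Si](C)(C)C(C)(C)C | intermediate
16 | but-3-yn-2-one | CC(=O)C#C | starting material
17 | 1-[(2R,3S)-3-(tert-butyldimethylsilyloxy)-6-methoxy-2-(prop-1-en-2-yl)-6-(trimethylsilyloxy)-2,3,3a,6-tetrahydro-1-benzofuran-5-yl]ethanone | C=C(C)[C@H]1OC2=CC(OC)(O[Si](C)(C)C)C(C(C)=O)=CC2[C@@H]1O[Si](C)(C)C(C)(C)C | intermediate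
18 | (2R,3S)-5-acetyl-3-(tert-butyldimethylsilyloxy)-2-(prop-1-en-2-yl)-3,3a-dihydro-1-benzofuran-6(2H)-one | C=C(C)[C@H]1OC2=CC(=O)C(C(C)=O)=CC2[C@@H]1O[Si](C)(C)C(C)(C)C | intermediate
19 | 1-[(2R,3S)-3-(tert-butyldimethylsilyloxy)-6-hydroxy-2-(prop-1-en-2-yl)-2,3-dihydro-1-benzofuran-5-yl]ethanone (trans) | C=C(C)[C@H]1Oc2cc(O)c(C(C)=O)cc2[C@@H]1O[Si](C)(C)C(C)(C)C | intermediate
20 | 1-[(2R,3S)-3,6-dihydroxy-2-(prop-1-en-2-yl)-2,3-dihydro-1-benzofuran-5-yl]ethanone | C=C(C)[C@H]1Oc2cc(O)c(C(C)=O)cc2[C@@H]1O | intermediate
21 | but-2-ynoic acid | CC#CC(=O)O | starting material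
22 | tert-butyl but-2-ynoate | CC#CC(=O)OC(C)(C)C | intermediate
23 | tert-butyl (2E)-2-(diisobutylalumanyl)but-2-enoate (Al cis to the β-hydrogen) | C/C=C(/[Al](CC(C)C)CC(C)C)C(=O)OC(C)(C)C | intermediate
24 | tert-butyl (2Z)-2-(hydroxymethyl)but-2-enoate | C/C=C(/CO)C(=O)OC(C)(C)C | intermediate
25 | tert-butyl (2Z)-2-(acetoxymethyl)but-2-enoate | C/C=C(/COC(C)=O)C(=O)OC(C)(C)C | intermediate
26 | (2Z)-2-(acetoxymethyl)but-2-enoic acid | C/C=C(/COC(C)=O)C(=O)O | intermediate
27 | (2Z)-2-(acetoxymethyl)but-2-enoyl chloride | C/C=C(/COC(C)=O)C(=O)Cl | intermediate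
28 | (2R,3S)-5-acetyl-6-hydroxy-2-(prop-1-en-2-yl)-2,3-dihydro-1-benzofuran-3-yl (2Z)-2-(acetoxymethyl)but-2-enoate | C=C(C)[C@H]1Oc2cc(O)c(C(C)=O)cc2[C@@H]1OC(=O)/C(=C\C)COC(C)=O | target

**Step count**

Total steps: 17. Longest linear sequence: 13 (steps 1 to 12, then step 17); the side-chain acid takes 4 steps (13 to 16).

**Steps most likely to fail**

Step 11. The cycloaddition may be outrun by oligomerisation of the ynone started by the nucleophilic ketene acetal, or by ionisation of the allylic C3 silyloxy group of the diene, which would end in a furan. The ketal of the adduct may also collapse with loss of silanol in place of methanol, which would leave an aryl methyl ether. The fallback sets out from diene 15 and uses an olefinic dienophile, with the aromatisation done as a separate oxidation. But-3-en-2-one in toluene at −40 to 0 °C should give the hexahydrobenzofuran ketal F1. Aqueous citric acid should convert it into the 5-acetyl-tetrahydrobenzofuran-6-one F2, in which the C6 oxygen is fixed as a carbonyl before any aromatisation, so no methyl ether can arise. Dehydrogenation with DDQ in dioxane at 23 °C should then give phenol 19, where the route is rejoined.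

Step 10. Deprotonation may occur at the vinylic α-carbon in place of the ring methylene, or the lithium dienolate may expel the β-silyloxy group before it is silylated. The fallback sets out from lactone 8 and puts the ring double bond in place by cross-coupling, so that no lithium dienolate is needed. KN(SiMe3)2 and ClP(O)(OPh)2 in THF at −78 °C should give the ketene acetal phosphate F3. Negishi coupling with BrZnCH2CO2Me under Pd(PPh3)4 catalysis should give the 4,5-dihydrofuran-2-ylacetate F4. Its doubly activated methylene should be silylated on oxygen by Et3N and Me3SiOTf at −78 °C, which rejoins the route at diene 15.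

Step 17. The phenol may be acylated in competition with the C3 alcohol, and the activated acyl unit may isomerise from Z to E or transpose its allylic acetate. Once the phenol is deprotonated, the new benzylic ester may also be expelled through a para-quinone methide. The fallback sets out from phenol 19 and masks the phenol before the alcohol is freed. iPr3SiOTf and 2,6-lutidine should give the aryl triisopropylsilyl ether F5. Pyridine-buffered HF·pyridine should remove only the alkyl silyl ether to give the C3 alcohol F6. Acylation with acid chloride 27 and pyridine, now with no second hydroxyl, should give the silylated ester F7. Bu4NF buffered with acetic acid at −20 °C should then free the phenol and rejoin the route at target 28.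

**Further compounds**

F1 | step 11 | 1-[(2R,3S)-3-(tert-butyldimethylsilyloxy)-6-methoxy-2-(prop-1-en-2-yl)-6-(trimethylsilyloxy)-2,3,3a,4,5,6-hexahydro-1-benzofuran-5-yl]ethanone | C=C(C)[C@H]1OC2=CC(OC)(O[Si](C)(C)C)C(C(C)=O)CC2[C@@H]1O[Si](C)(C)C(C)(C)C
F2 | step 11 | (2R,3S)-5-acetyl-3-(tert-butyldimethylsilyloxy)-2-(prop-1-en-2-yl)-3,3a,4,5-tetrahydro-1-benzofuran-6(2H)-one | C=C(C)[C@H]1OC2=CC(=O)C(C(C)=O)CC2[C@@H]1O[Si](C)(C)C(C)(C)C
F3 | step 10 | (2R,3S)-3-(tert-butyldimethylsilyloxy)-2-(prop-1-en-2-yl)-2,3-dihydrofuran-5-yl diphenyl phosphate | C=C(C)[C@H]1OC(OP(=O)(Oc2ccccc2)Oc2ccccc2)=C[C@@H]1O[Si](C)(C)C(C)(C)C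
F4 | step 10 | methyl 2-[(4S,5R)-4-(tert-butyldimethylsilyloxy)-5-(prop-1-en-2-yl)-4,5-dihydrofuran-2-yl]acetate | C=C(C)[C@H]1OC(CC(=O)OC)=C[C@@H]1O[Si](C)(C)C(C)(C)C
F5 | step 17 | 1-[(2R,3S)-3-(tert-butyldimethylsilyloxy)-2-(prop-1-en-2-yl)-6-(triisopropylsilyloxy)-2,3-dihydro-1-benzofuran-5-yl]ethanone | C=C(C)[C@H]1Oc2cc(O[Si](C(C)C)(C(C)C)C(C)C)c(C(C)=O)cc2[C@@H]1O[Si](C)(C)C(C)(C)C
F6 | step 17 | 1-[(2R,3S)-3-hydroxy-2-(prop-1-en-2-yl)-6-(triisopropylsilyloxy)-2,3-dihydro-1-benzofuran-5-yl]ethanone | C=C(C)[C@H]1Oc2cc(O[Si](C(C)C)(C(C)C)C(C)C)c(C(C)=O)cc2[C@@H]1O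
F7 | step 17 | (2R,3S)-5-acetyl-2-(prop-1-en-2-yl)-6-(triisopropylsilyloxy)-2,3-dihydro-1-benzofuran-3-yl (2Z)-2-(acetoxymethyl)but-2-enoate | C=C(C)[C@H]1Oc2cc(O[Si](C(C)C)(C(C)C)C(C)C)c(C(C)=O)cc2[C@@H]1OC(=O)/C(=C\C)COC(C)=O
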